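**Retrosynthetic overview**
1. Numbering used throughout: C1 and C3 are the free carbinols, C2 the CH2 between them, C4=C5 and C9=C10 the ring olefins, C6 the lactone O–CH, C7 the ring-fusion CH, C8 the angelate CH, and C11, C12, C13 the lactone α-carbon, carbonyl and exocyclic CH2.
2. The α-methylene-γ-lactone is made last, on the finished carbocycle: CO2 enters as C12 between C11 (alkenyl anion from a 1-bromovinyl group on C7) and C6 (allylic chloride), forming C11–C12 and O–C6 with inversion at C6.
3. Enabling feature: C6 is allylic to the C4=C5 ring olefin and bonded to C7, which carries the exocyclic C11=C13 unit, so the lactone atoms C6, C7 and C11 form a 1,3-related allylic electrophile/vinyl anion pair that lacks only CO2.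
4. Ten-membered ring first, by Nozaki–Hiyama–Kishi closure of C5–C6; C7 and C8 come from a thiazolidinethione syn-aldol of a 3-bromobut-3-enoyl unit with a (Z)-enal.
5. The C9–C10–C1–C2–C3–C4–C5 half is C2-symmetric: (3S,5S)-hepta-1,6-diyne-3,5-diol is turned into a bis-(Z)-iodoalkene by double anti-carbomagnesiation/iodination; angelate and desilylation come last.

Key step: step 16

Remark: in the zinc–ProPhenol aldol of step 1, the ligand is used as whichever enantiomer delivers the drawn configuration on this substrate pair.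

Step 1
Reactants: 1 4-(trimethylsilyl)but-3-yn-2-one; 2 3-(trimethylsilyl)prop-2-ynal
Product: 3 (S)-5-hydroxy-1,7-bis(trimethylsilyl)hepta-1,6-diyn-3-one
Conditions: ProPhenol (10 mol%, the enantiomer that delivers (S)-3), Et2Zn (20 mol%), 4 Å MS, THF, 0 °C
Reagents that add atoms: none
Why: Direct catalytic asymmetric aldol addition of a methyl ynone (dinuclear zinc–ProPhenol type), in which the zinc enolate of 1 should add to the non-enolisable ynal 2 inside the chiral pocket and set the carbinol centre as S.

Step 2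
Reactants: 3 (S)-5-hydroxy-1,7-bis(trimethylsilyl)hepta-1,6-diyn-3-one
Product: 4 (3S,5S)-1,7-bis(trimethylsilyl)hepta-1,6-diyne-3,5-diol
Conditions: Me4NBH(OAc)3, MeCN/AcOH (1:1), −30 °C
Reagents that add atoms: none
Why: Evans–Saksena 1,3-anti reduction, in which intramolecular hydride delivery from the alkoxy(acetoxy)borohydride through a chair-like transition state should set the new carbinol anti to the existing one and give the C2-symmetric (S,S)-diol.

Step 3
Reactants: 4 (3S,5S)-1,7-bis(trimethylsilyl)hepta-1,6-diyne-3,5-diol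
Product: 5 (3S,5S)-hepta-1,6-diyne-3,5-diol
Conditions: K2CO3 (0.2 equiv), MeOH, 0 °C → rt
Reagents that add atoms: none
Why: Base-catalysed methanolysis of the two alkynyl C–Si bonds (protodesilylation) should free both terminal alkynes without touching a stereocentre.

Step 4
Reactants: 5 (3S,5S)-hepta-1,6-diyne-3,5-diol
Product: 7 (1Z,3S,5S,6Z)-1,7-diiodo-2,6-dimethylhepta-1,6-diene-3,5-diol, via bis(alkenylmagnesium) alkoxide 6 (not isolated)
Conditions: MeMgBr (6 equiv), CuI (20 mol%), THF, −10 °C → rt; then I2 (2.5 equiv), −78 → 0 °C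
Reagents that add atoms: methylmagnesium bromide, C[Mg]Br; iodine, II
Why: Copper-catalysed anti-carbomagnesiation of propargylic alkoxides, in which each alkoxide should direct methyl to the proximal alkyne carbon and magnesium to the terminal carbon cis to the carbinol carbon, so that iodinolysis with retention gives both (Z)-iodoalkenes, that is both ring-olefin geometries.

Step 5
Reactants: 7 (1Z,3S,5S,6Z)-1,7-diiodo-2,6-dimethylhepta-1,6-diene-3,5-diol
Product: 8 (1Z,3S,5S,6Z)-3,5-bis(tert-butyldimethylsilyloxy)-1,7-diiodo-2,6-dimethylhepta-1,6-diene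
Conditions: TBSOTf, 2,6-lutidine, CH2Cl2, 0 °C
Reagents that add atoms: tert-butyldimethylsilyl trifluoromethanesulfonate, CC(C)(C)[Si](C)(C)OS(=O)(=O)C(F)(F)F
Why: Silylation of both secondary allylic alcohols with the silyl triflate should protect O1 and O3 until the last step.

Step 6
Reactants: 8 (1Z,3S,5S,6Z)-3,5-bis(tert-butyldimethylsilyloxy)-1,7-diiodo-2,6-dimethylhepta-1,6-diene
Product: 10 (2Z,4S,6S,7Z)-4,6-bis(tert-butyldimethylsilyloxy)-8-iodo-3,7-dimethylocta-2,7-dienal, via alkenyllithium 9 (not isolated)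
Conditions: n-BuLi (1.0 equiv), Et2O, −78 °C; then DMF, −78 → 0 °C
Reagents that add atoms: N,N-dimethylformamide, CN(C)C=O
Why: Iodine–lithium exchange with retention of olefin geometry followed by formylation; the two iodides are homotopic by C2 symmetry, so mono-exchange should give a single enal (statistical mono-functionalisation, unreacted 8 to be recycled).

Step 7
Reactants: 11 3-bromobut-3-en-1-ol
Product: 12 3-bromobut-3-enoic acid
Conditions: TEMPO (0.2 equiv), PhI(OAc)2 (2.2 equiv), MeCN/H2O (1:1), rt
Reagents that add atoms: water, O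
Why: Oxoammonium (TEMPO/PhI(OAc)2) oxidation of the primary alcohol through the aldehyde hydrate should give the acid without moving the β,γ-double bond or touching the vinyl bromide.

Step 8
Reactants: 12 3-bromobut-3-enoic acid; 13 (S)-4-benzylthiazolidine-2-thione
Product: 14 (S)-1-(4-benzyl-2-thioxothiazolidin-3-yl)-3-bromobut-3-en-1-one
Conditions: DCC, DMAP (0.1 equiv), CH2Cl2, 0 °C → rt
Reagents that add atoms: none
Why: Carbodiimide-mediated N-acylation of the auxiliary at low temperature should give the imide before the β,γ-unsaturated acyl group can isomerise.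

Step 9
Reactants: 14 (S)-1-(4-benzyl-2-thioxothiazolidin-3-yl)-3-bromobut-3-en-1-one; 10 (2Z,4S,6S,7Z)-4,6-bis(tert-butyldimethylsilyloxy)-8-iodo-3,7-dimethylocta-2,7-dienal
Product: 16 syn-aldol adduct (N-acyl thiazolidinethione carrying the chain C6(=O)–C7H(1-bromovinyl)–C8H(OH)–C9H=C10(Me)–C1H(OTBS)–C2H2–C3H(OTBS)–C4(Me)=C5H–I), via chlorotitanium enolate 15 (not isolated)
Conditions: TiCl4 (1.05 equiv), i-Pr2NEt (1.1 equiv), NMP (1.0 equiv), CH2Cl2, 0 °C; then 10, −78 → −40 °C
Reagents that add atoms: none
Why: Titanium-mediated Evans-type syn aldol of an N-acyl thiazolidinethione, in which the (Z)-enolate 15 should add through a closed non-chelated chair transition state on the face opposite the benzyl group, setting C7 and C8 syn with the absolute configuration dictated by the (S)-auxiliary.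

Step 10
Reactants: 16 syn-aldol adduct
Product: 17 8-O-triethylsilyl ether of 16
Conditions: TESOTf, 2,6-lutidine, CH2Cl2, −78 °C
Reagents that add atoms: triethylsilyl trifluoromethanesulfonate, CC[Si](CC)(CC)OS(=O)(=O)C(F)(F)F
Why: Silylation of the aldol hydroxyl should block retro-aldol cleavage and give an O8 group that can later be removed in the presence of the two TBS ethers.

Step 11
Reactants: 17 8-O-triethylsilyl ether of 16
Product: 18 (4Z,9Z)-2-(1-bromovinyl)-6,8-bis(tert-butyldimethylsilyloxy)-10-iodo-5,9-dimethyl-3-(triethylsilyloxy)deca-4,9-dienal (configuration as in 16; C1 of this name is C6)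
Conditions: i-Bu2AlH, CH2Cl2, −78 °C; aq. Rochelle salt
Reagents that add atoms: none
Why: Partial reduction of the N-acyl thiazolidinethione, whose tetrahedral aluminium adduct should collapse only on work-up, gives the aldehyde and releases the auxiliary.

Step 12
Reactants: 18 aldehyde (C6) with the (Z)-alkenyl iodide (C5)
Product: 19 (4Z,9Z)-7-(1-bromovinyl)-1,3-bis(tert-butyldimethylsilyloxy)-4,10-dimethyl-8-(triethylsilyloxy)cyclodeca-4,9-dien-6-ol (numbering of the overview), mixture of C6 epimers
Conditions: CrCl2 (10 equiv), NiCl2 (1 mol%), DMSO/THF (3:1), 0.002 M, slow addition, rt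
Reagents that add atoms: none
Why: Intramolecular Nozaki–Hiyama–Kishi reaction, in which the alkenylchromium formed from the iodide with retention of the Z geometry (the iodide reacts with zerovalent nickel far faster than the 1-bromovinyl group) should add to the aldehyde at high dilution and close the ten-membered ring; the C6 epimer mixture is levelled in step 13.

Step 13
Reactants: 19 macrocyclic allylic alcohol (C6 epimers)
Product: 20 the corresponding cyclodeca-4,9-dien-6-one
Conditions: Dess–Martin periodinane, pyridine, CH2Cl2, 0 °C → rt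
Reagents that add atoms: none
Why: Dess–Martin oxidation of the allylic alcohol under buffered conditions should give one enone from both epimers without epimerising C7.

Step 14
Reactants: 20 macrocyclic enone
Product: 21 (6S)-allylic alcohol (C6 configured as in the target)
Conditions: (S)-2-methyl-CBS-oxazaborolidine (1.0 equiv), catecholborane, toluene, −78 °C
Reagents that add atoms: none
Why: Corey–Bakshi–Shibata reduction, in which the oxazaborolidine should bind the carbonyl anti to the trisubstituted alkenyl arm and deliver hydride to the face that gives the 6S alcohol under reagent control, catecholborane at −78 °C leaving the olefins alone.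

Step 15
Reactants: 21 (6S)-allylic alcohol
Product: 22 (6R)-allylic chloride (6-epi)
Conditions: PPh3, hexachloroacetone, CH2Cl2, −20 → 0 °C
Reagents that add atoms: hexachloroacetone, O=C(C(Cl)(Cl)Cl)C(Cl)(Cl)Cl
Why: Appel-type chlorination with PPh3/hexachloroacetone, a combination that converts secondary allylic alcohols into chlorides without allylic transposition, should invert C6 by SN2 collapse of the alkoxyphosphonium chloride.

Step 16
Reactants: 22 (6R)-allylic chloride bearing the 1-bromovinyl group on C7
Product: 25 silyl-protected α-methylene-γ-lactone, via alkenyllithium 23 (not isolated), via lithium carboxylate 24 (not isolated)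
Conditions: t-BuLi (2.1 equiv), THF/Et2O/pentane (4:1:1), −100 °C; CO2 (dry gas), −100 → −78 °C; then DMPU, −78 → 45 °C
Reagents that add atoms: carbon dioxide, O=C=O
Why: Bromine–lithium exchange at the 1-bromovinyl group gives alkenyllithium 23, which captures CO2 at C11 to give the lithium 2-substituted acrylate 24 (new C11–C12 bond), and on warming with DMPU the carboxylate oxygen displaces the allylic chloride at C6 (new O–C6 bond) to give the α-methylene-γ-butyrolactone. The closest known reaction types are Parham-type exchange–cyclisation sequences run in the presence of alkyl halides, the carboxylation of 1-substituted vinyllithiums to 2-substituted acrylic acids, and the lactonisation of γ-halo carboxylates. The lactone ring closes in a 5-exo-tet SN2 mode. C6, the only new stereocentre, is set by inversion of the chloride of 22, whose configuration comes from steps 14 and 15; the C11 branch on C7 and the chlorine on C6 can lie anti, so backside attack should give the trans-fused lactone. The step needs exchange at C–Br to outrun any attack on C–Cl, which the −100 °C exchange in a pentane-rich medium and the immediate CO2 quench should secure, and O-alkylation at C6 rather than SN2′ attack at C4, which would build a quaternary centre in a seven-membered ring. Because C6 carries no oxygen in 22, closure by acylation is impossible and only the invertive alkylative closure can give a lactone.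

Step 17
Reactants: 25 silyl-protected α-methylene-γ-lactone
Product: 26 8-hydroxy lactone (O1 and O3 still TBS-protected)
Conditions: PPTS (0.2 equiv), MeOH/CH2Cl2 (1:4), 0 °C
Reagents that add atoms: none
Why: Acid-catalysed methanolysis should cleave the secondary triethylsilyl ether selectively, since it is far more labile than the two TBS ethers.

Step 18
Reactants: 26 8-hydroxy lactone; 27 angelic acid ((Z)-2-methylbut-2-enoic acid)
Product: 29 8-O-angeloyl lactone (O1 and O3 TBS-protected), via mixed anhydride 28 (not isolated)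
Conditions: 27, 2,4,6-trichlorobenzoyl chloride, Et3N, toluene, rt; then 26, 75 °C
Reagents that add atoms: none
Why: Yamaguchi-type esterification through the mixed anhydride without a nucleophilic catalyst, conditions chosen to avoid angelate-to-tiglate isomerisation, should acylate O8 with retention at C8.

Step 19
Reactants: 29 8-O-angeloyl lactone
Product: 30 CNP0152559.1 (target)
Conditions: HF·pyridine, pyridine, THF, 0 °C → rt
Reagents that add atoms: none
Why: Buffered fluoride desilylation should remove both TBS ethers without touching the angelate, the allylic lactone or the exocyclic methylene.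

**Compound list**
1 | 4-(trimethylsilyl)but-3-yn-2-one | CC(=O)C#C[Si](C)(C)C | starting material
2 | 3-(trimethylsilyl)prop-2-ynal | O=CC#C[Si](C)(C)C | starting material
3 | (S)-5-hydroxy-1,7-bis(trimethylsilyl)hepta-1,6-diyn-3-one | C[Si](C)(C)C#CC(=O)C[C@H](O)C#C[Si](C)(C)C | intermediate
4 | (3S,5S)-1,7-bis(trimethylsilyl)hepta-1,6-diyne-3,5-diol | C[Si](C)(C)C#C[C@@H](O)C[C@H](O)C#C[Si](C)(C)C | intermediate
5 | (3S,5S)-hepta-1,6-diyne-3,5-diol | C#C[C@@H](O)C[C@H](O)C#C | intermediate
6 | bis(bromomagnesium) alkoxide of (1Z,3S,5S,6Z)-1,7-bis(bromomagnesio)-2,6-dimethylhepta-1,6-diene-3,5-diol (not isolated) | Br[Mg]/C=C(/C)[C@@H](O[Mg]Br)C[C@H](O[Mg]Br)/C(C)=C\[Mg]Br | intermediate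
7 | (1Z,3S,5S,6Z)-1,7-diiodo-2,6-dimethylhepta-1,6-diene-3,5-diol | I/C=C(/C)[C@@H](O)C[C@H](O)/C(C)=C\I | intermediate
8 | (1Z,3S,5S,6Z)-3,5-bis(tert-butyldimethylsilyloxy)-1,7-diiodo-2,6-dimethylhepta-1,6-diene | I/C=C(/C)[C@@H](O[Si](C)(C)C(C)(C)C)C[C@H](O[Si](C)(C)C(C)(C)C)/C(C)=C\I | intermediate
9 | mono(alkenyllithium) from 8 (not isolated) | I/C=C(/C)[C@@H](O[Si](C)(C)C(C)(C)C)C[C@H](O[Si](C)(C)C(C)(C)C)/C(C)=C\[Li] | intermediate
10 | (2Z,4S,6S,7Z)-4,6-bis(tert-butyldimethylsilyloxy)-8-iodo-3,7-dimethylocta-2,7-dienal | I/C=C(/C)[C@@H](O[Si](C)(C)C(C)(C)C)C[C@H](O[Si](C)(C)C(C)(C)C)/C(C)=C\C=O | intermediate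
11 | 3-bromobut-3-en-1-ol | C=C(Br)CCO | starting material
12 | 3-bromobut-3-enoic acid | C=C(Br)CC(=O)O | intermediate
13 | (S)-4-benzylthiazolidine-2-thione | S=C1N[C@@H](Cc2ccccc2)CS1 | starting material
14 | (S)-1-(4-benzyl-2-thioxothiazolidin-3-yl)-3-bromobut-3-en-1-one | C=C(Br)CC(=O)N1[C@@H](Cc2ccccc2)CSC1=S | intermediate
15 | (Z)-chlorotitanium enolate of 14 (not isolated) | C=C(Br)/C=C(\O[Ti](Cl)(Cl)Cl)N1[C@@H](Cc2ccccc2)CSC1=S | intermediate
16 | syn-aldol adduct: N-acyl (S)-4-benzylthiazolidine-2-thione, 7,8-syn, free 8-OH, 1,3-bis-OTBS, (Z)-C9=C10, (Z)-C4=C5 iodide | O=C(N1[C@@H](Cc2ccccc2)CSC1=S)[C@@H](C(Br)=C)[C@H](O)/C=C(/C)[C@@H](O[Si](C)(C)C(C)(C)C)C[C@H](O[Si](C)(C)C(C)(C)C)/C(C)=C\I | intermediate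
17 | 8-O-triethylsilyl ether of 16 | O=C(N1[C@@H](Cc2ccccc2)CSC1=S)[C@@H](C(Br)=C)[C@H](O[Si](CC)(CC)CC)/C=C(/C)[C@@H](O[Si](C)(C)C(C)(C)C)C[C@H](O[Si](C)(C)C(C)(C)C)/C(C)=C\I | intermediate
18 | (4Z,9Z)-2-(1-bromovinyl)-6,8-bis(tert-butyldimethylsilyloxy)-10-iodo-5,9-dimethyl-3-(triethylsilyloxy)deca-4,9-dienal, configuration as in 16 | O=C[C@@H](C(Br)=C)[C@H](O[Si](CC)(CC)CC)/C=C(/C)[C@@H](O[Si](C)(C)C(C)(C)C)C[C@H](O[Si](C)(C)C(C)(C)C)/C(C)=C\I | intermediate
19 | (4Z,9Z)-7-(1-bromovinyl)-1,3-bis(tert-butyldimethylsilyloxy)-4,10-dimethyl-8-(triethylsilyloxy)cyclodeca-4,9-dien-6-ol, C6 epimer mixture, other centres as in 30 | OC1/C=C(/C)[C@@H](O[Si](C)(C)C(C)(C)C)C[C@H](O[Si](C)(C)C(C)(C)C)/C(C)=C\[C@@H](O[Si](CC)(CC)CC)[C@@H]1C(Br)=C | intermediate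
20 | the corresponding cyclodeca-4,9-dien-6-one | O=C1/C=C(/C)[C@@H](O[Si](C)(C)C(C)(C)C)C[C@H](O[Si](C)(C)C(C)(C)C)/C(C)=C\[C@@H](O[Si](CC)(CC)CC)[C@@H]1C(Br)=C | intermediate
21 | (6S)-alcohol of 19 (C6 as in the target) | O[C@H]1/C=C(/C)[C@@H](O[Si](C)(C)C(C)(C)C)C[C@H](O[Si](C)(C)C(C)(C)C)/C(C)=C\[C@@H](O[Si](CC)(CC)CC)[C@@H]1C(Br)=C | intermediate
22 | (6R)-chloride (6-epi), 7-(1-bromovinyl) | Cl[C@@H]1/C=C(/C)[C@@H](O[Si](C)(C)C(C)(C)C)C[C@H](O[Si](C)(C)C(C)(C)C)/C(C)=C\[C@@H](O[Si](CC)(CC)CC)[C@@H]1C(Br)=C | intermediate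
23 | alkenyllithium from 22 (not isolated) | Cl[C@@H]1/C=C(/C)[C@@H](O[Si](C)(C)C(C)(C)C)C[C@H](O[Si](C)(C)C(C)(C)C)/C(C)=C\[C@@H](O[Si](CC)(CC)CC)[C@@H]1C([Li])=C | intermediate
24 | lithium 2-substituted acrylate from 23 (not isolated) | Cl[C@@H]1/C=C(/C)[C@@H](O[Si](C)(C)C(C)(C)C)C[C@H](O[Si](C)(C)C(C)(C)C)/C(C)=C\[C@@H](O[Si](CC)(CC)CC)[C@@H]1C(=C)C(=O)[O-].[Li+] | intermediate
25 | trans-fused α-methylene-γ-lactone, 8-OTES, 1,3-bis-OTBS | C=C1C(=O)O[C@H]2/C=C(/C)[C@@H](O[Si](C)(C)C(C)(C)C)C[C@H](O[Si](C)(C)C(C)(C)C)/C(C)=C\[C@@H](O[Si](CC)(CC)CC)[C@H]12 | intermediate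
26 | 8-hydroxy lactone, 1,3-bis-OTBS | C=C1C(=O)O[C@H]2/C=C(/C)[C@@H](O[Si](C)(C)C(C)(C)C)C[C@H](O[Si](C)(C)C(C)(C)C)/C(C)=C\[C@@H](O)[C@H]12 | intermediate
27 | angelic acid, (Z)-2-methylbut-2-enoic acid | C/C=C(/C)C(=O)O | starting material
28 | angelic 2,4,6-trichlorobenzoic anhydride (not isolated) | C/C=C(/C)C(=O)OC(=O)c1c(Cl)cc(Cl)cc1Cl | intermediate
29 | 8-O-angeloyl lactone, 1,3-bis-OTBS | C=C1C(=O)O[C@H]2/C=C(/C)[C@@H](O[Si](C)(C)C(C)(C)C)C[C@H](O[Si](C)(C)C(C)(C)C)/C(C)=C\[C@@H](OC(=O)/C(C)=C\C)[C@H]12 | intermediate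
30 | CNP0152559.1, (1S,3S,6S,7R,8R,4Z,9Z) in the numbering of the overview | C=C1C(=O)O[C@H]2/C=C(/C)[C@@H](O)C[C@H](O)/C(C)=C\[C@@H](OC(=O)/C(C)=C\C)[C@H]12 | target

**Step count**
Total: 19 steps. Longest linear sequence: 17 steps (steps 1–6, then 9–19).

**Steps most likely to fail**

Step 16. What may go wrong: t-BuLi or the alkenyllithium may attack the allylic chloride (1,3-elimination, coupling) before CO2 is captured, the O8 silyl group may migrate to C11, or the carboxylate may eliminate HCl instead of alkylating at C6. The fallback sets out from 21 and closes the lactone without the chloride. Deprotonation of the hydroxyl with MeLi, bromine–lithium exchange with t-BuLi at −78 °C and a CO2 quench should give, after acidic work-up, the hydroxy acid F1. This should lactonise by acyl–oxygen closure with retention at C6 (cat. PPTS, or 2,4,6-trichlorobenzoyl chloride/Et3N if needed), and the route is rejoined at 25.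

Step 12. What may go wrong: the strained ten-membered transition state may lose to intermolecular coupling and oligomerisation, or the alkenylchromium may be protonated, so that C–I (or slowly C–Br) is reduced without ring closure. The fallback sets out from 17 and closes the ring by acylation instead of carbonyl addition. Aminolysis of the thiazolidinethione with MeNHOMe·HCl and imidazole should give the Weinreb amide F2. Slow addition of t-BuLi (2.0 equiv) to a dilute THF solution at −100 °C should then exchange the alkenyl iodide selectively, and the alkenyllithium should acylate intramolecularly (Parham-type cyclisation) to give enone 20 directly, where the route is rejoined.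

Step 14. What may go wrong: the ring conformation rather than the reagent may decide which carbonyl face is open, giving poor facial selectivity, or 1,4-reduction may compete. The fallback sets out from 20 and corrects C6 by substitution instead of by reagent control. Luche reduction (NaBH4, CeCl3·7H2O, MeOH, −78 °C) is run under substrate control; if it delivers the 6-epi alcohol F3, Mitsunobu inversion with 4-nitrobenzoic acid (PPh3, DIAD, THF) should give the inverted ester F4. Methanolysis (K2CO3, MeOH) then gives 21, where the route is rejoined.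

**Further compounds**
F1 | step 16 | hydroxy acid: (6S)-alcohol 21 with the 1-bromovinyl group replaced by a 1-carboxyvinyl group | O[C@H]1/C=C(/C)[C@@H](O[Si](C)(C)C(C)(C)C)C[C@H](O[Si](C)(C)C(C)(C)C)/C(C)=C\[C@@H](O[Si](CC)(CC)CC)[C@@H]1C(=C)C(=O)O
F2 | step 12 | N-methoxy-N-methyl amide corresponding to 17 | CON(C)C(=O)[C@@H](C(Br)=C)[C@H](O[Si](CC)(CC)CC)/C=C(/C)[C@@H](O[Si](C)(C)C(C)(C)C)C[C@H](O[Si](C)(C)C(C)(C)C)/C(C)=C\I
F3 | step 14 | (6R)-alcohol, the C6 epimer of 21 | O[C@@H]1/C=C(/C)[C@@H](O[Si](C)(C)C(C)(C)C)C[C@H](O[Si](C)(C)C(C)(C)C)/C(C)=C\[C@@H](O[Si](CC)(CC)CC)[C@@H]1C(Br)=C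
F4 | step 14 | 4-nitrobenzoate of 21 (C6 configured as in 21) | O=C(O[C@H]1/C=C(/C)[C@@H](O[Si](C)(C)C(C)(C)C)C[C@H](O[Si](C)(C)C(C)(C)C)/C(C)=C\[C@@H](O[Si](CC)(CC)CC)[C@@H]1C(Br)=C)c1ccc(cc1)[N+](=O)[O-]
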